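If solid substrate keeps dissolving, what ratio of target to starting material does this flask hold, and what is left of it once the solid is gone?

    solid substrate ⇌ starting material, rate k1*(cs1 - [starting material]) while solid is left; crystals form when [starting material] > cs1 (cs1 = 17 mM, k1 = 1.1 s⁻¹)
    gas phase ⇌ dissolved gas, rate k2*(csat - [dissolved gas]) (k2 = 9.7 s⁻¹, csat = 7.6 mM)
    dissolved gas + target → over-reacted product (k3 = 7.0 L mol⁻¹ s⁻¹)
    target → over-reaction product (k4 = 0.18 s⁻¹)
    starting material + dissolved gas ⇌ target (K5 = 460 L mol⁻¹, k5 = 14 L mol⁻¹ s⁻¹)

solid substrate 0.050 M; gas phase 7.6 mM (held); time 40 s

- solid substrate is a solid; its amount is given per volume of the solution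
- at the start none of the gas is dissolved
- at the start none of the solid substrate is in solution
- run time (flask): 40 s

- maple: doubling the transfer coefficient of step 2, all else as stated
- birch: doubling the saturation concentration of gas phase, all else as stated
- alder: doubling the dissolution coefficient of step 1, all else as stated
- elm: doubling the solubility in step 1, all else as stated

1. target at 40 s, in percent of the solid substrate charged
2. the change that raises the amount of target at 40 s, in percent of the solid substrate charged most ("none" if none brings more than 2 percentage points) (maple / birch / alder / elm / none)
3. amount of target at 40 s, in percent of the solid substrate charged, after elm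

We start with the gas. Dissolved gas is replaced faster than it is used, so we put it at 7.6 mM. The reversible step is then pseudo-first-order, forward at kf = 0.106 s⁻¹ and back at kb = 0.0304 s⁻¹. Target goes on to its two products at kd = 0.233 s⁻¹.

The bench rule sets a reversible step at equilibrium, here a ratio of 3.50. That is our zero of the scale. The rule needs target to fall back faster than it goes on, but kd/kb = 7.66, so it fails here. We use instead the hold H = kf/(kb+kd), the ratio of target to starting material at which making balances both losses of target: 0.404.

Starting material is then used net at g = kd·H = 0.0941 s⁻¹. Against dissolving, it stands at A = 15.7 mM. Dividing the charge less (1+H)A by gA, and ignoring the start-up lag, we reckon that the solid lasts 19.0 s. The solution then drains at 0.0671 s⁻¹, and we commit to y = 3.09 %.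

Under elm, we reckon that A doubles and the solid lasts 2.05 s, giving 1.98 %. Under birch, H becomes 0.672, g becomes 0.192 s⁻¹ and A becomes 14.5 mM. Under alder, A becomes 16.3 mM. Maple enters none of this. Scoring the gains against 2 percentage points gives none.

The forecast, higher than our y, says 4.5 %, none and 2.3 % after elm, since a doubling “only uses up the substrate sooner and leaves more time for decay”. The flask gives 4.54 %, none and 2.08 % after elm.

At 15.0 s in the flask, target falls back at 0.13 of the rate at which it goes on, and its half-life toward over-reaction product, 3.9 s, is short against 40 s. At 20.0 s the flask holds 12.3 % target on 31.4 % starting material, a ratio of 0.392 against H. It also still holds 12.1 % solid substrate then, past our reckoned 19.0 s.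

The neighbour read at 15 s still has 26.5 % solid substrate, so H times A gives 12.6 % of the charge as target. That neighbour holds 12.1 %.

The constants were drawn at random within sensible limits.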